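**Retrosynthetic overview**

1. Astepyrazinol B comes from its O-(4-methoxybenzyl) lactim ether by acidolysis; the pyrazinone travels through the route as that 2-alkoxypyrazine.
2. Feature used: ring A of the oxindole has only H at C4, C5 and C6 and the prenyl group at C7 next to the nitrogen-bearing C7a. C7a–C7–C6–C5 is therefore read as C2–C3–C4–C5 of a 3-prenyl-2-amidofuran, and C3a–C4 as a vinyl group hung from C3.
3. Key disconnection: C3a–C7a and C4–C5 by an intramolecular furan Diels–Alder reaction of an N-Boc-N-furyl imide. Lactam ring B and the carbocycle close together; the oxygen bridge then opens and water is lost, so benzene ring A is made last and de novo.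
4. The imide comes from Boc-protected 3-prenyl-2-aminofuran (Curtius rearrangement of 3-prenylfuran-2-carboxylic acid, itself from 3-bromofuran-2-carboxylic acid and prenyl bromide) and an (S)-alpha-vinyl acid. The acid is made by auxiliary-controlled deconjugative alkylation of a crotonyl imide, which sets C3.
5. The pyrazinylmethyl bromide comes from 3-methylpyrazin-2(1H)-one by C5 bromination, O-PMB protection, C6 magnesiation and formylation, methoxide SNAr, reduction and Appel bromination; the pyrazine and furan rings are bought.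

Key step: step 12

Remark: C3 is (S) as read from the SMILES. Because C3–H of a 3-monoalkyl oxindole is labile to base, the oxindole is formed and handled only under neutral or acidic conditions, and the Boc group is allowed to leave during the key step.
Abbreviations: PMB = 4-methoxybenzyl; Pz = 3-methoxy-6-[(4-methoxybenzyl)oxy]-5-methylpyrazin-2-yl; Pz-methyl = Pz–CH2–.

**Route**

Step 1
Reactants: 1 3-methylpyrazin-2(1H)-one
Product: 2 5-bromo-3-methylpyrazin-2(1H)-one
Conditions: NBS (1.05 equiv), DMF, 0 °C to rt, dark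
Reagents that add atoms: N-bromosuccinimide, O=C1CCC(=O)N1Br
Why: Electrophilic aromatic bromination, in which the enamide carbon C5 is the most nucleophilic free ring position of the 2(1H)-pyrazinone because C3 is blocked by the methyl group.

Step 2
Reactants: 2 5-bromo-3-methylpyrazin-2(1H)-one
Product: 3 5-bromo-2-[(4-methoxybenzyl)oxy]-3-methylpyrazine
Conditions: PMBCl (1.2 equiv), Ag2CO3 (0.7 equiv), PhMe, 80 °C, dark
Reagents that add atoms: 4-methoxybenzyl chloride, COc1ccc(CCl)cc1
Why: Silver-salt O-alkylation of an ambident lactam, in which the silver pyrazinolate should be benzylated on oxygen to give the lactim ether and not the N-benzyl lactam.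

Step 3
Reactants: 3 5-bromo-2-[(4-methoxybenzyl)oxy]-3-methylpyrazine
Product: 5 3-bromo-6-[(4-methoxybenzyl)oxy]-5-methylpyrazine-2-carbaldehyde, via arylmagnesium chloride 4 (not isolated)
Conditions: TMPMgCl·LiCl (1.2 equiv; TMP = 2,2,6,6-tetramethylpiperidide), THF, −40 °C; DMF (3 equiv), −40 to 0 °C; aq NH4Cl
Reagents that add atoms: N,N-dimethylformamide, CN(C)C=O
Why: Directed magnesiation followed by formylation, in which the only ring C–H (flanked by N1 and C–Br) is the kinetically most acidic site, the hindered magnesium amide should neither exchange the bromine nor metalate the lateral methyl group at −40 °C, and the arylmagnesium adds to DMF.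

Step 4
Reactants: 5 3-bromo-6-[(4-methoxybenzyl)oxy]-5-methylpyrazine-2-carbaldehyde
Product: 7 {3-methoxy-6-[(4-methoxybenzyl)oxy]-5-methylpyrazin-2-yl}methanol, via methoxy aldehyde 6 (not isolated)
Conditions: NaOMe (1.2 equiv), MeOH–THF, 0 °C to rt; then NaBH4 (1 equiv), 0 °C; aq NH4Cl
Reagents that add atoms: sodium methoxide, [Na+].[O-]C
Why: SNAr followed by hydride reduction, in which the bromide ortho to the formyl group and alpha to a ring nitrogen should be displaced by methoxide much faster than the PMB-oxy group, and NaBH4 then reduces the aldehyde in the same flask.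

Step 5
Reactants: 7 {3-methoxy-6-[(4-methoxybenzyl)oxy]-5-methylpyrazin-2-yl}methanol
Product: 8 2-(bromomethyl)-3-methoxy-6-[(4-methoxybenzyl)oxy]-5-methylpyrazine
Conditions: CBr4 (1.3 equiv), PPh3 (1.3 equiv), CH2Cl2, 0 °C; used at once
Reagents that add atoms: carbon tetrabromide, BrC(Br)(Br)Br
Why: Appel reaction, in which bromide displaces the oxyphosphonium salt of the primary heterobenzylic alcohol under neutral conditions that spare the acid-labile PMB lactim ether.

Step 6
Reactants: 9 (S)-4-benzyloxazolidin-2-one; 10 (E)-but-2-enoyl chloride (crotonoyl chloride)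
Product: 12 (S)-4-benzyl-3-[(E)-but-2-enoyl]oxazolidin-2-one, via lithium oxazolidinide 11 (not isolated)
Conditions: n-BuLi (1.0 equiv), THF, −78 °C; then 10 (1.1 equiv), −78 to 0 °C
Reagents that add atoms: none
Why: N-acylation of the lithiated oxazolidinone with an acid chloride, the standard way to an Evans imide.

Step 7
Reactants: 12 (S)-4-benzyl-3-[(E)-but-2-enoyl]oxazolidin-2-one; 8 2-(bromomethyl)-3-methoxy-6-[(4-methoxybenzyl)oxy]-5-methylpyrazine
Product: 14 (S)-4-benzyl-3-[(2S)-2-(Pz-methyl)but-3-enoyl]oxazolidin-2-one, via sodium dienolate 13 (not isolated)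
Conditions: 12 (1.3 equiv), NaN(SiMe3)2 (1.25 equiv), THF, −78 °C; then 8 (1.0 equiv), −78 to −45 °C; aq NH4Cl
Reagents that add atoms: none
Why: Auxiliary-controlled deconjugative alpha-alkylation (Evans alkylation of a dienolate), in which gamma-deprotonation gives the chelated (Z)-dienolate and the bromide adds at the alpha carbon on the face opposite the benzyl group, which sets the (S) centre that becomes C3 (the descriptor is S because vinyl outranks the pyrazinylmethyl group) and moves the double bond out of conjugation.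

Step 8
Reactants: 14 (S)-4-benzyl-3-[(2S)-2-(Pz-methyl)but-3-enoyl]oxazolidin-2-one
Product: 16 (2S)-2-(Pz-methyl)but-3-enoic acid, via lithium peroxycarboxylate 15 (not isolated)
Conditions: LiOH (2 equiv), 30% H2O2 (4 equiv), THF–H2O, 0 °C; aq Na2SO3; 1 M HCl to pH 4, 0 °C
Reagents that add atoms: hydrogen peroxide, OO
Why: Hydroperoxide cleavage of the N-acyl oxazolidinone, in which LiOOH attacks the exocyclic carbonyl selectively at 0 °C under conditions too weakly basic to epimerise or conjugate the alpha-vinyl centre.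

Step 9
Reactants: 17 3-bromofuran-2-carboxylic acid; 18 1-bromo-3-methylbut-2-ene (prenyl bromide)
Product: 20 3-(3-methylbut-2-en-1-yl)furan-2-carboxylic acid, via lithium 3-lithiofuran-2-carboxylate 19 (not isolated)
Conditions: n-BuLi (2.1 equiv), THF, −78 °C; then 18 (1.3 equiv), −78 to 0 °C; aq HCl
Reagents that add atoms: none
Why: Halogen–lithium exchange followed by SN2 alkylation, in which the second equivalent of n-BuLi exchanges the C3 bromine of the lithium carboxylate and the chelated 3-furyllithium displaces bromide at the primary carbon of prenyl bromide.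

Step 10
Reactants: 20 3-(3-methylbut-2-en-1-yl)furan-2-carboxylic acid
Product: 23 tert-butyl [3-(3-methylbut-2-en-1-yl)furan-2-yl]carbamate, via acyl azide 21 (not isolated), via isocyanate 22 (not isolated)
Conditions: DPPA (1.1 equiv), Et3N (1.2 equiv), PhMe, rt then 85 °C; t-BuOH (10 equiv), 85 °C
Reagents that add atoms: diphenylphosphoryl azide, [N-]=[N+]=NP(=O)(Oc1ccccc1)Oc1ccccc1; tert-butanol, CC(C)(C)O
Why: Curtius rearrangement, in which the acyl azide loses N2 with migration of the furyl group and tert-butanol traps the isocyanate as the Boc-protected 2-aminofuran.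

Step 11
Reactants: 16 (2S)-2-(Pz-methyl)but-3-enoic acid; 23 tert-butyl [3-(3-methylbut-2-en-1-yl)furan-2-yl]carbamate
Product: 26 tert-butyl N-[(2S)-2-(Pz-methyl)but-3-enoyl]-N-[3-(3-methylbut-2-en-1-yl)furan-2-yl]carbamate, via acyl fluoride 24 (not isolated), via lithium carbamate 25 (not isolated)
Conditions: 16, cyanuric fluoride (0.4 equiv), pyridine (1 equiv), CH2Cl2, −10 °C, cold aq wash; 23, LiN(SiMe3)2 (0.98 equiv), THF, −78 °C, then 24, −78 to −40 °C; AcOH quench
Reagents that add atoms: none
Why: N-acylation of a lithium carbamate with an acyl fluoride, chosen because the fluoride is made under nearly neutral conditions and forms a ketene far less readily than a chloride, so that a cold acylation with no excess base should leave the alpha-vinyl centre and the position of the double bond untouched.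

Step 12
Reactants: 26 tert-butyl N-[(2S)-2-(Pz-methyl)but-3-enoyl]-N-[3-(3-methylbut-2-en-1-yl)furan-2-yl]carbamate
Product: 30 (3S)-3-(Pz-methyl)-7-(3-methylbut-2-en-1-yl)indolin-2-one, via N-Boc oxanorbornene adduct 27 (not isolated), via N-H oxanorbornene lactam 28 (not isolated), via 5-hydroxy-4,5-dihydrooxindole 29 (not isolated)
Conditions: degassed PhMe (0.01 M), BHT (5 mol %), sealed tube, 110 °C until 26 is consumed, then 170 °C
Reagents that add atoms: none
Why: The 2-imidofuran is the electron-rich diene and the tethered vinyl group the dienophile of an intramolecular furan Diels–Alder reaction, the closest known reaction type being the cycloaddition, bridge opening and dehydration of 2-amidofurans with tethered alkenes that gives indolines. The three-atom N–C(=O)–C3 tether permits only the fused mode, so lactam ring B closes through the new C3a–C7a bond (internal vinyl carbon to furan C2) and the six-membered carbocycle closes through the new C4–C5 bond (terminal vinyl carbon to furan C5), both in the one [4+2] event. The doubly acylated nitrogen of adduct 27 is expected to hold the oxygen bridge until the Boc group is lost as isobutene and CO2 at 170 °C; the lactam nitrogen lone pair of 28 then opens the C7a–O bond, C3a loses its proton to give dienol 29, and loss of water across C4–C5 makes benzene ring A with the prenyl group at C7. The sp3 centres formed at C3a, C5 and C7a all disappear on aromatisation, so no new stereocentre remains and the diastereomer mixture of the adduct converges. The step needs regiocontrol, which the tether fixes, and retention at the spectator carbon C3, which is served by the absence of any base, by consuming the beta,gamma-unsaturated imide at 110 °C before the hot stage, and by high dilution against intermolecular addition.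

Step 13
Reactants: 30 (3S)-3-(Pz-methyl)-7-(3-methylbut-2-en-1-yl)indolin-2-one
Product: 31 astepyrazinol B
Conditions: TFA–CH2Cl2 (1:9), anisole (5 equiv), 0 °C
Reagents that add atoms: none
Why: Acidolysis of a PMB lactim ether, in which protonation of the pyrazine nitrogen makes the pyrazinone a good leaving group and anisole (used in place of a silane, which would reduce the prenyl alkene) captures the 4-methoxybenzyl cation.

**Compound list**

1 | 3-methylpyrazin-2(1H)-one | Cc1ncc[nH]c1=O | starting material
2 | 5-bromo-3-methylpyrazin-2(1H)-one | Cc1nc(Br)c[nH]c1=O | intermediate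
3 | 5-bromo-2-[(4-methoxybenzyl)oxy]-3-methylpyrazine | Cc1nc(Br)cnc1OCc1ccc(OC)cc1 | intermediate
4 | {3-bromo-6-[(4-methoxybenzyl)oxy]-5-methylpyrazin-2-yl}magnesium chloride (LiCl complex) | Cc1nc(Br)c([Mg]Cl)nc1OCc1ccc(OC)cc1 | intermediate
5 | 3-bromo-6-[(4-methoxybenzyl)oxy]-5-methylpyrazine-2-carbaldehyde | Cc1nc(Br)c(C=O)nc1OCc1ccc(OC)cc1 | intermediate
6 | 3-methoxy-6-[(4-methoxybenzyl)oxy]-5-methylpyrazine-2-carbaldehyde | COc1nc(C)c(OCc2ccc(OC)cc2)nc1C=O | intermediate
7 | {3-methoxy-6-[(4-methoxybenzyl)oxy]-5-methylpyrazin-2-yl}methanol | COc1nc(C)c(OCc2ccc(OC)cc2)nc1CO | intermediate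
8 | 2-(bromomethyl)-3-methoxy-6-[(4-methoxybenzyl)oxy]-5-methylpyrazine | COc1nc(C)c(OCc2ccc(OC)cc2)nc1CBr | intermediate
9 | (S)-4-benzyloxazolidin-2-one | O=C1N[C@@H](Cc2ccccc2)CO1 | starting material
10 | (E)-but-2-enoyl chloride (crotonoyl chloride) | C/C=C/C(Cl)=O | starting material
11 | lithium (S)-4-benzyl-2-oxooxazolidin-3-ide | [Li]N1[C@@H](Cc2ccccc2)COC1=O | intermediate
12 | (S)-4-benzyl-3-[(E)-but-2-enoyl]oxazolidin-2-one | C/C=C/C(=O)N1[C@@H](Cc2ccccc2)COC1=O | intermediate
13 | sodium (1Z)-1-[(S)-4-benzyl-2-oxooxazolidin-3-yl]buta-1,3-dien-1-olate | C=C/C=C(\O[Na])N1[C@@H](Cc2ccccc2)COC1=O | intermediate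
14 | (S)-4-benzyl-3-[(2S)-2-({3-methoxy-6-[(4-methoxybenzyl)oxy]-5-methylpyrazin-2-yl}methyl)but-3-enoyl]oxazolidin-2-one | COc1nc(C)c(OCc2ccc(OC)cc2)nc1C[C@@H](C=C)C(=O)N1[C@@H](Cc2ccccc2)COC1=O | intermediate
15 | lithium (2S)-2-({3-methoxy-6-[(4-methoxybenzyl)oxy]-5-methylpyrazin-2-yl}methyl)but-3-eneperoxoate | COc1nc(C)c(OCc2ccc(OC)cc2)nc1C[C@@H](C=C)C(=O)OO[Li] | intermediate
16 | (2S)-2-({3-methoxy-6-[(4-methoxybenzyl)oxy]-5-methylpyrazin-2-yl}methyl)but-3-enoic acid | COc1nc(C)c(OCc2ccc(OC)cc2)nc1C[C@@H](C=C)C(=O)O | intermediate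
17 | 3-bromofuran-2-carboxylic acid | OC(=O)c1occc1Br | starting material
18 | 1-bromo-3-methylbut-2-ene (prenyl bromide) | CC(C)=CCBr | starting material
19 | lithium 3-lithiofuran-2-carboxylate | [Li]OC(=O)c1occc1[Li] | intermediate
20 | 3-(3-methylbut-2-en-1-yl)furan-2-carboxylic acid | OC(=O)c1occc1CC=C(C)C | intermediate
21 | 3-(3-methylbut-2-en-1-yl)furan-2-carbonyl azide | [N-]=[N+]=NC(=O)c1occc1CC=C(C)C | intermediate
22 | 2-isocyanato-3-(3-methylbut-2-en-1-yl)furan | O=C=Nc1occc1CC=C(C)C | intermediate
23 | tert-butyl [3-(3-methylbut-2-en-1-yl)furan-2-yl]carbamate | CC(C)=CCc1ccoc1NC(=O)OC(C)(C)C | intermediate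
24 | (2S)-2-({3-methoxy-6-[(4-methoxybenzyl)oxy]-5-methylpyrazin-2-yl}methyl)but-3-enoyl fluoride | COc1nc(C)c(OCc2ccc(OC)cc2)nc1C[C@@H](C=C)C(F)=O | intermediate
25 | lithium salt of 23 (N-lithio carbamate) | CC(C)=CCc1ccoc1N([Li])C(=O)OC(C)(C)C | intermediate
26 | tert-butyl N-[(2S)-2-({3-methoxy-6-[(4-methoxybenzyl)oxy]-5-methylpyrazin-2-yl}methyl)but-3-enoyl]-N-[3-(3-methylbut-2-en-1-yl)furan-2-yl]carbamate (key-step precursor) | COc1nc(C)c(OCc2ccc(OC)cc2)nc1C[C@@H](C=C)C(=O)N(C(=O)OC(C)(C)C)c1occc1CC=C(C)C | intermediate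
27 | tert-butyl (3S)-3-({3-methoxy-6-[(4-methoxybenzyl)oxy]-5-methylpyrazin-2-yl}methyl)-7-(3-methylbut-2-en-1-yl)-2-oxo-2,3,3a,4-tetrahydro-5,7a-epoxyindole-1(5H)-carboxylate (mixture at C3a, C5, C7a) | COc1nc(C)c(OCc2ccc(OC)cc2)nc1C[C@@H]1C(=O)N(C(=O)OC(C)(C)C)C23OC(CC12)C=C3CC=C(C)C | intermediate
28 | (3S)-3-({3-methoxy-6-[(4-methoxybenzyl)oxy]-5-methylpyrazin-2-yl}methyl)-7-(3-methylbut-2-en-1-yl)-1,3,3a,4-tetrahydro-5,7a-epoxyindol-2(5H)-one (mixture at C3a, C5, C7a) | COc1nc(C)c(OCc2ccc(OC)cc2)nc1C[C@@H]1C(=O)NC23OC(CC12)C=C3CC=C(C)C | intermediate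
29 | (3S)-5-hydroxy-3-({3-methoxy-6-[(4-methoxybenzyl)oxy]-5-methylpyrazin-2-yl}methyl)-7-(3-methylbut-2-en-1-yl)-1,3,4,5-tetrahydro-2H-indol-2-one (mixture at C5) | COc1nc(C)c(OCc2ccc(OC)cc2)nc1C[C@@H]1C(=O)NC2=C1CC(O)C=C2CC=C(C)C | intermediate
30 | (3S)-3-({3-methoxy-6-[(4-methoxybenzyl)oxy]-5-methylpyrazin-2-yl}methyl)-7-(3-methylbut-2-en-1-yl)indolin-2-one (key-step product, O-PMB astepyrazinol B) | COc1nc(C)c(OCc2ccc(OC)cc2)nc1C[C@@H]1C(=O)Nc2c(CC=C(C)C)cccc21 | intermediate
31 | astepyrazinol B, (3S)-3-[(3-methoxy-5-methyl-6-oxo-1,6-dihydropyrazin-2-yl)methyl]-7-(3-methylbut-2-en-1-yl)indolin-2-one | COc1nc(C)c(=O)[nH]c1C[C@@H]1C(=O)Nc2c(CC=C(C)C)cccc21 | target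

**Step count and risks**

Total step count: 13. Longest linear sequence: 10 steps (steps 1, 2, 3, 4, 5, 7, 8, 11, 12, 13).

Steps most likely to fail:

1. Step 12. The cycloaddition may stall because an unactivated vinyl group is a poor dienophile, the oxygen bridge of the imide-type adduct may resist opening, or C3 may epimerise by enolisation during the hot stage. The fallback sets out from 8 and 9 and comes back at 30; it brings ring A in ready-made and closes the lactam by nitro reduction. Commercial (3-bromo-2-nitrophenyl)acetic acid would be joined to 9 (pivaloyl chloride, Et3N, LiCl, THF) to give (S)-4-benzyl-3-[2-(3-bromo-2-nitrophenyl)acetyl]oxazolidin-2-one F1. Its sodium enolate (NaN(SiMe3)2, THF, −78 °C) would be alkylated with 8 in an Evans alkylation to give (S)-4-benzyl-3-[(2S)-2-(3-bromo-2-nitrophenyl)-3-Pz-propanoyl]oxazolidin-2-one F2; the centre should again be (S), because the aryl group takes the place and the priority rank of the vinyl group. Fe powder and NH4Cl in EtOH–H2O at 70 °C would reduce the nitro group, and the aniline should close onto the imide carbonyl with loss of 9 to give (3S)-7-bromo-3-(Pz-methyl)indolin-2-one F3. Stille coupling with tributyl(3-methylbut-2-en-1-yl)stannane and Pd(PPh3)4 in DMF at 90 °C would then place the prenyl group on C7 and give 30.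

2. Step 11. The alpha-vinyl centre may be lost by enolisation or ketene formation, or the double bond may migrate into conjugation, while the lithium carbamate is acylated. The fallback sets out from 20 and 16 and comes back at 26; it makes the amide bond without any strong base. Acid 20 would be converted with DPPA and Et3N in toluene at 80 °C, with no alcohol present, into isocyanate 22. Acid 16 would be added at 80 °C, so that the mixed carbamic carboxylic anhydride F4 loses CO2 and gives the secondary amide (2S)-2-(Pz-methyl)-N-[3-(3-methylbut-2-en-1-yl)furan-2-yl]but-3-enamide F5 (acylation of an isocyanate by a carboxylic acid). Boc2O with catalytic DMAP in MeCN at 0 °C would then put the Boc group on nitrogen and give 26.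

3. Step 3. The base may metalate the C3 methyl group laterally, or the ortho-bromo arylmagnesium may eliminate to a hetaryne, instead of undergoing clean ring magnesiation. The fallback sets out from 3 and comes back at 7; it brings the carbon in by cross-coupling. Pd-catalysed C–O coupling of 3 with methanol (Pd2(dba)3, tBuBrettPhos, Cs2CO3, PhMe, 60 °C) would give 5-methoxy-2-[(4-methoxybenzyl)oxy]-3-methylpyrazine F6. NBS in MeCN at 0 °C should brominate the only ring C–H, ortho to the methoxy group, to give 2-bromo-3-methoxy-6-[(4-methoxybenzyl)oxy]-5-methylpyrazine F7. Stille coupling with Bu3SnCH2OH and Pd(PPh3)4 in dioxane at 90 °C would then deliver alcohol 7.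

Further compounds
F1 | step 12 | (S)-4-benzyl-3-[2-(3-bromo-2-nitrophenyl)acetyl]oxazolidin-2-one | O=C(Cc1cccc(Br)c1[N+](=O)[O-])N1[C@@H](Cc2ccccc2)COC1=O
F2 | step 12 | (S)-4-benzyl-3-[(2S)-2-(3-bromo-2-nitrophenyl)-3-{3-methoxy-6-[(4-methoxybenzyl)oxy]-5-methylpyrazin-2-yl}propanoyl]oxazolidin-2-one | COc1nc(C)c(OCc2ccc(OC)cc2)nc1C[C@@H](c1cccc(Br)c1[N+](=O)[O-])C(=O)N1[C@@H](Cc2ccccc2)COC1=O
F3 | step 12 | (3S)-7-bromo-3-({3-methoxy-6-[(4-methoxybenzyl)oxy]-5-methylpyrazin-2-yl}methyl)indolin-2-one | COc1nc(C)c(OCc2ccc(OC)cc2)nc1C[C@@H]1C(=O)Nc2c(Br)cccc21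
F4 | step 11 | (2S)-2-({3-methoxy-6-[(4-methoxybenzyl)oxy]-5-methylpyrazin-2-yl}methyl)but-3-enoic [3-(3-methylbut-2-en-1-yl)furan-2-yl]carbamic anhydride | COc1nc(C)c(OCc2ccc(OC)cc2)nc1C[C@@H](C=C)C(=O)OC(=O)Nc1occc1CC=C(C)C
F5 | step 11 | (2S)-2-({3-methoxy-6-[(4-methoxybenzyl)oxy]-5-methylpyrazin-2-yl}methyl)-N-[3-(3-methylbut-2-en-1-yl)furan-2-yl]but-3-enamide | COc1nc(C)c(OCc2ccc(OC)cc2)nc1C[C@@H](C=C)C(=O)Nc1occc1CC=C(C)C
F6 | step 3 | 5-methoxy-2-[(4-methoxybenzyl)oxy]-3-methylpyrazine | COc1cnc(OCc2ccc(OC)cc2)c(C)n1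
F7 | step 3 | 2-bromo-3-methoxy-6-[(4-methoxybenzyl)oxy]-5-methylpyrazine | COc1nc(C)c(OCc2ccc(OC)cc2)nc1Br
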